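**Retrosynthetic overview**
- The acrylic acid is added last: the C=C bond is cut back to a C5 aldehyde (Knoevenagel–Doebner), and the phenol acetate is removed in the same pot.
- Only one ring is built, the dihydrofuran; both benzene rings are bought. It closes at C3a–C3 by 5-exo aryl-radical cyclisation of an ortho-iodoaryl 1-arylallyl ether with O2 capture, which sets C3 trans to the C2 aryl and delivers the CH2OH.
- Key disconnection: the aryl O–C2 bond, made by a site-selective, branched- and enantioselective Ir-catalysed allylic etherification of an unprotected iodocatechol aldehyde with a linear cinnamyl carbonate (sets C2).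
- Precursors: the iodocatechol by O-demethylation of an iodovanillin; the carbonate from a cinnamate ester (reduction, then methoxycarbonylation).

Target as read: trans-(2R,3S)-dihydrobenzofuran with 2-(3,4-dimethoxyphenyl), 3-CH2OH, 7-OH and an E acrylic acid at C5.
Assumption: L is the (Ra,Rc,Rc)-BINOL N,N-bis(1-phenylethyl)phosphoramidite, taken to give the R ether as in published phenoxide etherifications of cinnamyl carbonates; its antipode is used if the sense proves opposite.

**Step 1**
Reactants: 1 methyl (2E)-3-(3,4-dimethoxyphenyl)prop-2-enoate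
Product: 2 (2E)-3-(3,4-dimethoxyphenyl)prop-2-en-1-ol
Conditions: iBu2AlH (2.3 equiv), CH2Cl2, −78 → 0 °C; aq. KNaC4H4O6 (potassium sodium tartrate) work-up
Reagents that add atoms: none
Why: 1,2-Hydride reduction of a conjugated ester with iBu2AlH gives the E allylic alcohol without touching the C=C bond, and no stereocentre is formed.

**Step 2**
Reactants: 2 (2E)-3-(3,4-dimethoxyphenyl)prop-2-en-1-ol
Product: 3 (2E)-3-(3,4-dimethoxyphenyl)prop-2-en-1-yl methyl carbonate
Conditions: ClCO2Me (1.3 equiv), pyridine (2 equiv), CH2Cl2, 0 °C → rt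
Reagents that add atoms: methyl chloroformate, COC(=O)Cl
Why: O-Alkoxycarbonylation of a primary allylic alcohol with a chloroformate gives the linear carbonate that serves as leaving group for iridium π-allyl formation.

**Step 3**
Reactants: 4 4-hydroxy-3-iodo-5-methoxybenzaldehyde (5-iodovanillin)
Product: 5 3,4-dihydroxy-5-iodobenzaldehyde
Conditions: AlCl3 (1.1 equiv), pyridine (4.4 equiv), CH2Cl2, reflux, 24 h; then aq. HCl
Reagents that add atoms: none
Why: Lewis-acid aryl methyl ether cleavage (AlCl3–pyridine demethylation) works because aluminium chelated between the phenoxide and the neighbouring methoxy oxygen activates that methyl for SN2 attack by pyridine, leaving the aryl iodide and aldehyde intact.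

**Step 4**
Reactants: 3 (2E)-3-(3,4-dimethoxyphenyl)prop-2-en-1-yl methyl carbonate; 5 3,4-dihydroxy-5-iodobenzaldehyde
Product: 7 2-{[(1R)-1-(3,4-dimethoxyphenyl)prop-2-en-1-yl]oxy}-5-formyl-3-iodophenyl acetate, via free phenol ether 6 (not isolated)
Conditions: 5 (1.2 equiv), [Ir(cod)Cl]2 (2 mol%), (Ra,Rc,Rc)-L (4 mol%; pre-activated with n-PrNH2, volatiles removed), THF, 25 °C, no added base, stopped when 3 is consumed; then Ac2O, Et3N, DMAP (cat.), 0 °C
Reagents that add atoms: acetic anhydride, CC(=O)OC(C)=O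
Why: Proposed new method: a site-selective iridium-catalysed asymmetric allylic etherification of an unprotected catechol, whose closest known reaction is the [Ir(cod)Cl]2/phosphoramidite-catalysed branched-selective etherification of cinnamyl carbonates with mono-phenoxides; oxidative addition of 3 to the cyclometalated monovalent iridium complex gives a trivalent iridium π-allyl and methyl carbonate, which loses CO2 to methoxide that deprotonates only the 4-OH of 5 (para to CHO and ortho to I, estimated 2–3 pKa units more acidic than the 3-OH), and this phenoxide attacks the aryl-bearing allyl terminus anti to the metal on the face left open by the ligand, so the branched O4 ether with the R stereocentre (the future C2) forms while the never-ionised 3-OH stays free for the in-pot acetylation.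

**Step 5**
Reactants: 7 2-{[(1R)-1-(3,4-dimethoxyphenyl)prop-2-en-1-yl]oxy}-5-formyl-3-iodophenyl acetate
Product: 9 (2R,3S)-2-(3,4-dimethoxyphenyl)-5-formyl-3-(hydroxymethyl)-2,3-dihydro-1-benzofuran-7-yl acetate, via primary hydroperoxide 8 (not isolated)
Conditions: Bu3SnH (1.5 equiv, syringe pump), dry air, toluene, 0 °C → rt; then PPh3
Reagents that add atoms: dioxygen, O=O
Why: Oxygenative radical cyclisation (iodine abstraction by Bu3Sn•, aryl-radical 5-exo-trig closure onto the vinyl group, O2 capture of the primary radical, PPh3 reduction of the hydroperoxide) works because ring closure far outruns O2 or Sn–H trapping of the aryl radical, and the chair-like Beckwith–Houk transition state with the C2 aryl pseudo-equatorial places the new CH2 trans to it, setting C3 as S (estimated trans:cis near 6:1, minor isomer removed by chromatography) without touching C2.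

**Step 6**
Reactants: 9 (2R,3S)-2-(3,4-dimethoxyphenyl)-5-formyl-3-(hydroxymethyl)-2,3-dihydro-1-benzofuran-7-yl acetate
Product: 11 (2E)-3-[(2R,3S)-2-(3,4-dimethoxyphenyl)-7-hydroxy-3-(hydroxymethyl)-2,3-dihydro-1-benzofuran-5-yl]prop-2-enoic acid, via acetoxy acrylic acid 10 (not isolated)
Conditions: CH2(CO2H)2 (3 equiv), pyridine, piperidine (0.2 equiv), 85 °C; then aq. LiOH, rt; then aq. HCl to pH 3
Reagents that add atoms: malonic acid, OC(=O)CC(=O)O
Why: Knoevenagel–Doebner condensation gives only the E acrylic acid by piperidine-catalysed addition of malonic acid and decarboxylative elimination, the LiOH stage then saponifies the aryl acetate, and neither stage can epimerise C2 or C3 because the ring carries no carbonyl group at C3.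

**Compound list**
1 | methyl (2E)-3-(3,4-dimethoxyphenyl)prop-2-enoate | COC(=O)/C=C/c1ccc(OC)c(OC)c1 | starting material
2 | (2E)-3-(3,4-dimethoxyphenyl)prop-2-en-1-ol | OC/C=C/c1ccc(OC)c(OC)c1 | intermediate
3 | (2E)-3-(3,4-dimethoxyphenyl)prop-2-en-1-yl methyl carbonate | COC(=O)OC/C=C/c1ccc(OC)c(OC)c1 | intermediate
4 | 4-hydroxy-3-iodo-5-methoxybenzaldehyde (5-iodovanillin) | COc1cc(C=O)cc(I)c1O | starting material
5 | 3,4-dihydroxy-5-iodobenzaldehyde | O=Cc1cc(O)c(O)c(I)c1 | intermediate
6 | 4-{[(1R)-1-(3,4-dimethoxyphenyl)prop-2-en-1-yl]oxy}-3-hydroxy-5-iodobenzaldehyde | C=C[C@@H](Oc1c(O)cc(C=O)cc1I)c1ccc(OC)c(OC)c1 | intermediate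
7 | 2-{[(1R)-1-(3,4-dimethoxyphenyl)prop-2-en-1-yl]oxy}-5-formyl-3-iodophenyl acetate | C=C[C@@H](Oc1c(OC(C)=O)cc(C=O)cc1I)c1ccc(OC)c(OC)c1 | intermediate
8 | (2R,3S)-2-(3,4-dimethoxyphenyl)-5-formyl-3-(hydroperoxymethyl)-2,3-dihydro-1-benzofuran-7-yl acetate | COc1ccc([C@@H]2Oc3c(OC(C)=O)cc(C=O)cc3[C@H]2COO)cc1OC | intermediate
9 | (2R,3S)-2-(3,4-dimethoxyphenyl)-5-formyl-3-(hydroxymethyl)-2,3-dihydro-1-benzofuran-7-yl acetate | COc1ccc([C@@H]2Oc3c(OC(C)=O)cc(C=O)cc3[C@H]2CO)cc1OC | intermediate
10 | (2E)-3-[(2R,3S)-7-(acetyloxy)-2-(3,4-dimethoxyphenyl)-3-(hydroxymethyl)-2,3-dihydro-1-benzofuran-5-yl]prop-2-enoic acid | COc1ccc([C@@H]2Oc3c(OC(C)=O)cc(/C=C/C(=O)O)cc3[C@H]2CO)cc1OC | intermediate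
11 | (2E)-3-[(2R,3S)-2-(3,4-dimethoxyphenyl)-7-hydroxy-3-(hydroxymethyl)-2,3-dihydro-1-benzofuran-5-yl]prop-2-enoic acid (CNP0193199.1) | COc1ccc([C@@H]2Oc3c(O)cc(/C=C/C(=O)O)cc3[C@H]2CO)cc1OC | target

**Step count and risks**
Total steps: 6. Longest linear sequence: 5 (steps 1, 2, 4, 5, 6).

Three steps most likely to fail:

1. Step 4 (the proposed new step). Risks: O3 versus O4 selectivity, a sluggish hindered and acidic phenoxide, and branched-to-linear isomerisation of the product by the catalyst. Fallback with known chemistry, setting out from 5 and coming back at 7: the site selection is moved into a protecting-group operation. 5 is peracetylated (Ac2O, pyridine) to 5-formyl-3-iodo-1,2-phenylene diacetate F1. Its more activated acetate (para to the aldehyde, ortho to iodine) is cleaved by one equivalent of piperidine at 0 °C to give 5-formyl-2-hydroxy-3-iodophenyl acetate F2. F2, now a mono-phenol, is coupled as its lithium phenoxide with 3 under the established [Ir(cod)Cl]2/phosphoramidite etherification of ortho-substituted phenoxides, which gives 7 directly.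

2. Step 5. Risks: autoxidation of the aldehyde under the aerobic tin conditions, and a modest trans:cis ratio. Fallback, setting out from 7 and coming back at 11: the aldehyde is converted first and O2 is replaced by a nitroxide trap. 7 is olefinated with Ph3P=CHCO2Me to methyl (2E)-3-[3-(acetyloxy)-4-{[(1R)-1-(3,4-dimethoxyphenyl)prop-2-en-1-yl]oxy}-5-iodophenyl]prop-2-enoate F3. Bu3SnH and TEMPO in degassed benzene at 70 °C (aryl-radical 5-exo cyclisation with nitroxide capture) give methyl (2E)-3-[(2R,3S)-7-(acetyloxy)-2-(3,4-dimethoxyphenyl)-3-{[(2,2,6,6-tetramethylpiperidin-1-yl)oxy]methyl}-2,3-dihydro-1-benzofuran-5-yl]prop-2-enoate F4. Zn in AcOH/THF/water cleaves the N–O bond to methyl (2E)-3-[(2R,3S)-7-(acetyloxy)-2-(3,4-dimethoxyphenyl)-3-(hydroxymethyl)-2,3-dihydro-1-benzofuran-5-yl]prop-2-enoate F5. LiOH in THF/water then removes the methyl ester and the acetate to give 11.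

3. Step 6. Risks: incomplete condensation or loss of material in hot pyridine. Fallback, setting out from 9 and coming back at 11: the two carbons are added with a phosphorus ylide. 9 and Ph3P=CHCO2Et in toluene at 60 °C give ethyl (2E)-3-[(2R,3S)-7-(acetyloxy)-2-(3,4-dimethoxyphenyl)-3-(hydroxymethyl)-2,3-dihydro-1-benzofuran-5-yl]prop-2-enoate F6. LiOH in THF/water at rt cleaves the ethyl ester and the acetate in one operation to give 11.

**Further compounds**
F1 | step 4 | 5-formyl-3-iodo-1,2-phenylene diacetate | CC(=O)Oc1cc(C=O)cc(I)c1OC(C)=O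
F2 | step 4 | 5-formyl-2-hydroxy-3-iodophenyl acetate | CC(=O)Oc1cc(C=O)cc(I)c1O
F3 | step 5 | methyl (2E)-3-[3-(acetyloxy)-4-{[(1R)-1-(3,4-dimethoxyphenyl)prop-2-en-1-yl]oxy}-5-iodophenyl]prop-2-enoate | C=C[C@@H](Oc1c(OC(C)=O)cc(/C=C/C(=O)OC)cc1I)c1ccc(OC)c(OC)c1
F4 | step 5 | methyl (2E)-3-[(2R,3S)-7-(acetyloxy)-2-(3,4-dimethoxyphenyl)-3-{[(2,2,6,6-tetramethylpiperidin-1-yl)oxy]methyl}-2,3-dihydro-1-benzofuran-5-yl]prop-2-enoate | COc1ccc([C@@H]2Oc3c(OC(C)=O)cc(/C=C/C(=O)OC)cc3[C@H]2CON4C(C)(C)CCCC4(C)C)cc1OC
F5 | step 5 | methyl (2E)-3-[(2R,3S)-7-(acetyloxy)-2-(3,4-dimethoxyphenyl)-3-(hydroxymethyl)-2,3-dihydro-1-benzofuran-5-yl]prop-2-enoate | COc1ccc([C@@H]2Oc3c(OC(C)=O)cc(/C=C/C(=O)OC)cc3[C@H]2CO)cc1OC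
F6 | step 6 | ethyl (2E)-3-[(2R,3S)-7-(acetyloxy)-2-(3,4-dimethoxyphenyl)-3-(hydroxymethyl)-2,3-dihydro-1-benzofuran-5-yl]prop-2-enoate | COc1ccc([C@@H]2Oc3c(OC(C)=O)cc(/C=C/C(=O)OCC)cc3[C@H]2CO)cc1OC
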